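## Retrosynthetic overview

The target is epiafzelechin-(4β→8)-epiafzelechin-(4β→8)-epiafzelechin; the two outer flavan units are taken from (−)-epiafzelechin and only the middle unit is built from two arenes and a three-carbon chain.
Last C–C disconnection: the upper interflavan bond, C4 (upper unit)–C8 (middle unit), leading to a C8-bromine-capped C4 electrophile and a benzylated dimer (Friedel–Crafts coupling).
Key disconnection: the pyran ring (ring C) of the middle unit is opened at C4–C4a together with the lower interflavan bond C4–C8 (lower unit), leading to an acyclic aryloxy acetal and benzylated epiafzelechin.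
Enabling feature: C4 of the middle unit is a carbon at aldehyde oxidation level bonded to two phloroglucinol-type ring carbons (C4a of its own ring A, ortho to O1 at C8a, and C8 of the lower ring A). As an acetal it is attacked first by C4a (ring closure), and the new ring A with O1, O5 and O7 then stabilises the C4 cation that C8 of the lower unit captures anti to O3.
C2 and C3 of the middle unit come from one catalytic asymmetric cis-epoxidation followed by invertive opening with 3,5-bis(benzyloxy)phenol, and C4 is relayed from C3. Ring order: rings of the outer units (bought), rings A and B of the middle unit (bought arenes), ring C of the middle unit last.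

Key step: step 9

Assumption: (−)-epiafzelechin of natural (2R,3R) configuration is used as a purchased starting material that supplies both outer flavan units.

## Route

Step 1
Reactants: 1 1-(benzyloxy)-4-iodobenzene; 2 3,3-diethoxyprop-1-yne
Product: 3 1-(benzyloxy)-4-(3,3-diethoxyprop-1-yn-1-yl)benzene
Conditions: Pd(PPh3)2Cl2 (2 mol%), CuI (4 mol%), Et3N, THF, rt
Reagents that add atoms: none
Why: Sonogashira coupling of an aryl iodide with a terminal alkyne; the acetal and the benzyl ether are inert and no stereocentre is formed.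

Step 2
Reactants: 3 aryl alkyne acetal
Product: 4 (Z)-1-(benzyloxy)-4-(3,3-diethoxyprop-1-en-1-yl)benzene
Conditions: H2 (1 atm), Pd/CaCO3 poisoned with Pb(OAc)2, quinoline, EtOAc, rt
Reagents that add atoms: none
Why: Syn semi-hydrogenation of the alkyne on lead-poisoned palladium (Lindlar reduction) should stop at the Z-alkene, whose geometry is the source of the later 2,3-cis relationship, and the poisoned catalyst does not cleave the aryl benzyl ether.

Step 3
Reactants: 4 Z-alkene acetal
Product: 5 (2S,3S)-2-[4-(benzyloxy)phenyl]-3-(diethoxymethyl)oxirane (cis-epoxide)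
Conditions: (S,S)-N,N'-bis(3,5-di-tert-butylsalicylidene)-1,2-cyclohexanediaminomanganese chloride (5 mol%), 4-phenylpyridine N-oxide (0.2 equiv), aq. NaOCl (pH 11.3), CH2Cl2, 0 °C
Reagents that add atoms: sodium hypochlorite, [Na+].[O-]Cl
Why: Jacobsen–Katsuki epoxidation, for which cis-disubstituted aryl alkenes are the best substrate class: side-on approach of the Z-alkene to the oxo-manganese salen complex should transfer oxygen to one enantioface, the (S,S)-catalyst being chosen by analogy with cis-β-methylstyrene and cis-cinnamate esters to make the benzylic carbon S, so that both stereocentres of the cis-(2S,3S)-epoxide are set here by the catalyst while the basic two-phase medium spares the acetal and the acid-labile epoxide.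

Step 4
Reactants: 5 cis-epoxide; 6 3,5-bis(benzyloxy)phenol
Product: 7 (2S,3R)-3-[3,5-bis(benzyloxy)phenoxy]-3-[4-(benzyloxy)phenyl]-1,1-diethoxypropan-2-ol (syn)
Conditions: 6 (1.3 equiv), Cs2CO3 (0.2 equiv), DMF, 90 °C
Reagents that add atoms: none
Why: Base-mediated SN2 ring opening of an aryl epoxide by a phenoxide: attack should occur at the benzylic carbon, which is electronically activated whereas the other carbon is deactivated and shielded by the adjacent acetal, with clean inversion (S to R) and no change at the carbinol carbon, which turns the cis-epoxide into the syn aryloxy alcohol that maps onto a 2,3-cis flavan.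

Step 5
Reactants: 7 syn aryloxy alcohol
Product: 8 (2S,3R)-2-(benzyloxy)-3-[3,5-bis(benzyloxy)phenoxy]-3-[4-(benzyloxy)phenyl]propanal diethyl acetal
Conditions: NaH, BnBr, Bu4NI (cat.), DMF, 0 °C → rt
Reagents that add atoms: benzyl bromide, BrCc1ccccc1
Why: Williamson etherification of the secondary alkoxide; no stereocentre is touched and the benzyl group keeps all protecting groups removable in one hydrogenolysis.

Step 6
Reactants: 9 (−)-epiafzelechin
Product: 10 3,5,7,4'-tetra-O-benzyl-epiafzelechin
Conditions: NaH (4.5 equiv), BnBr (4.5 equiv), DMF, 0 °C → rt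
Reagents that add atoms: benzyl bromide, BrCc1ccccc1
Why: Williamson etherification of the three phenoxides and the C3 alkoxide with benzyl bromide; C2 and C3 are not touched and the uniform benzyl protection allows a single final hydrogenolysis.

Step 7
Reactants: 10 tetra-O-benzyl-epiafzelechin
Product: 11 (2R,3R,4S)-3,5,7-tris(benzyloxy)-2-[4-(benzyloxy)phenyl]-4-(2-ethoxyethoxy)chromane (4β)
Conditions: DDQ (2 equiv), 2-ethoxyethanol (5 equiv), CH2Cl2, rt
Reagents that add atoms: 2-ethoxyethanol, CCOCCO
Why: DDQ-mediated benzylic oxidation: hydride abstraction from C4, the position ortho/para to the three oxygens of ring A, gives the flavan-4-yl cation, which 2-ethoxyethanol should trap anti to the pseudo-axial 3-benzyloxy group (4β, 3,4-trans), while the aryl and alkyl benzyl ethers are too slow to compete at room temperature.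

Step 8
Reactants: 11 4β-(2-ethoxyethoxy) flavan
Product: 12 (2R,3R,4S)-8-bromo-3,5,7-tris(benzyloxy)-2-[4-(benzyloxy)phenyl]-4-(2-ethoxyethoxy)chromane
Conditions: NBS (1.05 equiv), CH2Cl2, −20 °C
Reagents that add atoms: N-bromosuccinimide, O=C1CCC(=O)N1Br
Why: Electrophilic aromatic bromination with NBS should occur at C8, the most nucleophilic and least hindered carbon of ring A, and the bromine caps this position so that 12 can later act only as an electrophile; no stereocentre is touched.

Step 9
Reactants: 8 aryloxy acetal; 10 tetra-O-benzyl-epiafzelechin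
Product: 14 octa-O-benzyl epiafzelechin-(4β→8)-epiafzelechin, via 4-ethoxyflavan 13 (not isolated)
Conditions: 10 (3 equiv), TMSOTf (0.3 equiv), CH2Cl2, −78 → −30 °C; then Et3N
Reagents that add atoms: none
Why: Catalytic TMSOTf ionises the diethyl acetal of 8 to an oxocarbenium ion at C4, which the ring carbon ortho to the aryl ether oxygen (the future C4a, also ortho and para to the two benzyloxy groups) attacks in an intramolecular Friedel–Crafts alkylation, a 6-exo-trig closure of the pyran ring through C4–C4a that gives 4-ethoxyflavan 13. Under the same acid 13 loses ethanol to the flavan-4-yl cation, now stabilised by O1, O5 and O7 of the newly fused ring A, and C8 of 10 adds to it in a second, intermolecular Friedel–Crafts alkylation that forms the lower interflavan bond. The closest known reactions are the acid-mediated cyclisation of 3-aryloxypropanal acetals to 4-alkoxychromans and the Lewis acid-promoted coupling of 4-alkoxyflavan-3-ol ethers with C8 of a second flavan. The only new stereocentre, C4, is set by substrate control: in the 2,3-cis half-chair the 3-benzyloxy group is pseudo-axial and the arene enters anti to it, giving the 3,4-trans (4β) bond, while C2 and C3 are carried unchanged from 8. The step needs ring closure to outrun intermolecular capture of the first cation (secured by the six-membered intramolecular mode onto a triply activated carbon), C8 rather than C6 selectivity in 10 (C8 is flanked by the ring oxygen and is the less hindered site) and suppression of self-condensation at the free C8 of the new unit (excess of 10, low temperature).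

Step 10
Reactants: 14 octa-O-benzyl dimer; 12 bromine-capped C4 electrophile
Product: 15 8-bromo-3,5,7,4'-tetra-O-benzyl-epiafzelechin-(4β→8)-3,5,7,4'-tetra-O-benzyl-epiafzelechin-(4β→8)-3,5,7,4'-tetra-O-benzyl-epiafzelechin
Conditions: 12 (1.1 equiv), TMSOTf (0.3 equiv), CH2Cl2, −78 → −40 °C; then Et3N
Reagents that add atoms: none
Why: Lewis acid-promoted Friedel–Crafts interflavan coupling: TMSOTf ionises the 4-(2-ethoxyethoxy) group of 12, the free C8 of the middle unit of 14 (flanked by the ring oxygen, more reactive than either C6) attacks the cation anti to the 3-benzyloxy group to set the new C4 centre 4β by substrate control, and the C8 bromine of 12 excludes self-condensation.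

Step 11
Reactants: 15 protected bromo trimer
Product: 16 epiafzelechin-(4β→8)-epiafzelechin-(4β→8)-epiafzelechin (target)
Conditions: H2 (1 atm), Pd(OH)2/C, Et3N (2 equiv), THF/MeOH/H2O, rt
Reagents that add atoms: none
Why: Catalytic hydrogenolysis on Pd(OH)2/C should cleave the twelve benzyl ethers and, with Et3N as HBr scavenger, the aryl C–Br bond, while the interflavan C–C bonds, the pyran rings and all stereocentres are untouched.

## Compound list

1 | 1-(benzyloxy)-4-iodobenzene | Ic1ccc(OCc2ccccc2)cc1 | starting material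
2 | 3,3-diethoxyprop-1-yne | C#CC(OCC)OCC | starting material
3 | 1-(benzyloxy)-4-(3,3-diethoxyprop-1-yn-1-yl)benzene | CCOC(OCC)C#Cc1ccc(OCc2ccccc2)cc1 | intermediate
4 | (Z)-1-(benzyloxy)-4-(3,3-diethoxyprop-1-en-1-yl)benzene | CCOC(OCC)/C=C\c1ccc(OCc2ccccc2)cc1 | intermediate
5 | (2S,3S)-2-[4-(benzyloxy)phenyl]-3-(diethoxymethyl)oxirane (cis) | CCOC(OCC)[C@H]1O[C@H]1c1ccc(OCc2ccccc2)cc1 | intermediate
6 | 3,5-bis(benzyloxy)phenol | Oc1cc(OCc2ccccc2)cc(OCc2ccccc2)c1 | starting material
7 | (2S,3R)-3-[3,5-bis(benzyloxy)phenoxy]-3-[4-(benzyloxy)phenyl]-1,1-diethoxypropan-2-ol | C(c1ccccc1)Oc1cc(OCc2ccccc2)cc(O[C@H](c2ccc(OCc3ccccc3)cc2)[C@H](O)C(OCC)OCC)c1 | intermediate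
8 | (2S,3R)-2-(benzyloxy)-3-[3,5-bis(benzyloxy)phenoxy]-3-[4-(benzyloxy)phenyl]propanal diethyl acetal | C(c1ccccc1)Oc1cc(OCc2ccccc2)cc(O[C@H](c2ccc(OCc3ccccc3)cc2)[C@H](OCc2ccccc2)C(OCC)OCC)c1 | intermediate
9 | (−)-epiafzelechin, (2R,3R)-2-(4-hydroxyphenyl)chromane-3,5,7-triol | O[C@@H]1Cc2c(O)cc(O)cc2O[C@@H]1c1ccc(O)cc1 | starting material
10 | 3,5,7,4'-tetra-O-benzyl-epiafzelechin, (2R,3R)-3,5,7-tris(benzyloxy)-2-[4-(benzyloxy)phenyl]chromane | C(c1ccccc1)O[C@@H]1Cc2c(OCc3ccccc3)cc(OCc3ccccc3)cc2O[C@@H]1c1ccc(OCc2ccccc2)cc1 | intermediate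
11 | (2R,3R,4S)-3,5,7-tris(benzyloxy)-2-[4-(benzyloxy)phenyl]-4-(2-ethoxyethoxy)chromane (4β, trans to O3) | CCOCCO[C@H]1c2c(OCc3ccccc3)cc(OCc3ccccc3)cc2O[C@H](c2ccc(OCc3ccccc3)cc2)[C@@H]1OCc1ccccc1 | intermediate
12 | (2R,3R,4S)-8-bromo-3,5,7-tris(benzyloxy)-2-[4-(benzyloxy)phenyl]-4-(2-ethoxyethoxy)chromane (4β) | CCOCCO[C@H]1c2c(OCc3ccccc3)cc(OCc3ccccc3)c(Br)c2O[C@H](c2ccc(OCc3ccccc3)cc2)[C@@H]1OCc1ccccc1 | intermediate
13 | (2R,3R)-3,5,7-tris(benzyloxy)-2-[4-(benzyloxy)phenyl]-4-ethoxychromane (both C4 epimers) | CCOC1c2c(OCc3ccccc3)cc(OCc3ccccc3)cc2O[C@H](c2ccc(OCc3ccccc3)cc2)[C@@H]1OCc1ccccc1 | intermediate (not isolated)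
14 | octa-O-benzyl epiafzelechin-(4β→8)-epiafzelechin: (2R,3R,4R)-3,5,7-tris(benzyloxy)-2-[4-(benzyloxy)phenyl]-4-[(2R,3R)-3,5,7-tris(benzyloxy)-2-[4-(benzyloxy)phenyl]chroman-8-yl]chromane | C(c1ccccc1)O[C@@H]1Cc2c(OCc3ccccc3)cc(OCc3ccccc3)c([C@H]3c4c(OCc5ccccc5)cc(OCc5ccccc5)cc4O[C@H](c4ccc(OCc5ccccc5)cc4)[C@@H]3OCc3ccccc3)c2O[C@@H]1c1ccc(OCc2ccccc2)cc1 | intermediate
15 | 8-bromo-3,5,7,4'-tetra-O-benzyl-epiafzelechin-(4β→8)-3,5,7,4'-tetra-O-benzyl-epiafzelechin-(4β→8)-3,5,7,4'-tetra-O-benzyl-epiafzelechin (all units 2R,3R; both interflavan bonds 4β, trans to O3) | C(c1ccccc1)O[C@@H]1Cc2c(OCc3ccccc3)cc(OCc3ccccc3)c([C@H]3c4c(OCc5ccccc5)cc(OCc5ccccc5)c([C@H]5c6c(OCc7ccccc7)cc(OCc7ccccc7)c(Br)c6O[C@H](c6ccc(OCc7ccccc7)cc6)[C@@H]5OCc5ccccc5)c4O[C@H](c4ccc(OCc5ccccc5)cc4)[C@@H]3OCc3ccccc3)c2O[C@@H]1c1ccc(OCc2ccccc2)cc1 | intermediate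
16 | epiafzelechin-(4β→8)-epiafzelechin-(4β→8)-epiafzelechin (upper unit 2R,3R,4R; middle unit 2R,3R,4S; lower unit 2R,3R) | Oc1ccc([C@H]2Oc3c(c(O)cc(O)c3[C@H]3c4c(O)cc(O)cc4O[C@H](c4ccc(O)cc4)[C@@H]3O)[C@H](c3c(O)cc(O)c4c3O[C@H](c3ccc(O)cc3)[C@H](O)C4)[C@H]2O)cc1 | target

## Step count and risks

Total step count: 11. Longest linear sequence: 8 steps (steps 1, 2, 3, 4, 5, 9, 10, 11).

Steps most likely to fail:

1. Step 9 (key step). What may go wrong: capture of the first oxocarbenium ion by 10 before ring closure, acid-induced ionisation of the benzylic C2–O1 ether with loss of configuration at C2, or self-condensation through the free C8 of the newly formed unit. The fallback sets out from 8 and 10 and reverses the order of the two C–C bond formations, still closing the pyran ring of the middle unit last. Mild acetal hydrolysis of 8 (wet Amberlyst-15 in acetone) would give the aldehyde (2S,3R)-2-(benzyloxy)-3-[3,5-bis(benzyloxy)phenoxy]-3-[4-(benzyloxy)phenyl]propanal F1. Bromination of 10 with NBS at C8 would give 8-bromo-3,5,7,4'-tetra-O-benzyl-epiafzelechin F2. Bromine–lithium exchange of F2 (n-BuLi, THF, −78 °C) and addition of the aryllithium to F1 would give the diaryl-type carbinol 2-(benzyloxy)-3-[3,5-bis(benzyloxy)phenoxy]-3-[4-(benzyloxy)phenyl]-1-(tetra-O-benzyl-epiafzelechin-8-yl)propan-1-ol F3 as a mixture of carbinol epimers, which does not matter. Catalytic TMSOTf in CH2Cl2 at low temperature would then ionise the carbinol to a cation stabilised by ring A of the lower unit, and intramolecular Friedel–Crafts alkylation of the phenoxy ring would close the pyran ring, the 4-aryl group being expected to take the pseudo-axial position trans to the 3-benzyloxy group. The fallback comes back to the route at 14.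

2. Step 3. What may go wrong: leakage to the trans-epoxide through bond rotation in the stepwise oxygen transfer to this electron-rich styrene, and incomplete facial selectivity. The fallback sets out from 4 and replaces enantioselective catalysis by resolution through the enantiopure coupling partner. Epoxidation of 4 with dimethyldioxirane (acetone, −20 °C), a concerted and stereospecific oxygen transfer, would give the racemic cis-epoxide, that is 5 together with its enantiomer (2R,3R)-2-[4-(benzyloxy)phenyl]-3-(diethoxymethyl)oxirane F4. Steps 4 and 5 on the racemate would give 7 and 8 together with their enantiomers, the (2R,3S)-aryloxy alcohol F5 and the (2R,3S)-benzyl ether acetal F6. In step 9 the enantiopure 10 would turn the two enantiomers into diastereomers, 14 and octa-O-benzyl ent-epiafzelechin-(4α→8)-epiafzelechin F7, to be separated by chromatography. The fallback comes back to the route at 14.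

3. Step 10. What may go wrong: competing attack at C6 of the middle or lower unit of 14 and slow coupling at the hindered C8, leading to regioisomeric trimers. The fallback sets out from 12, 6 and 5 and attaches the upper unit before the middle pyran ring exists, so that the 4→8 connectivity is fixed by construction. TMSOTf-promoted Friedel–Crafts coupling of 12 with 6 at the carbon ortho to the free hydroxyl (less hindered than the carbon between the two benzyloxy groups) would give 2-(8-bromo-3,5,7,4'-tetra-O-benzyl-epiafzelechin-4β-yl)-3,5-bis(benzyloxy)phenol F8. Its phenoxide would open epoxide 5 as in step 4 to give the syn aryloxy alcohol F9, and benzylation as in step 5 would give the aryloxy acetal F10. The cascade of step 9 with 10 would then close the pyran ring at the only free ortho carbon and form the lower interflavan bond. The fallback comes back to the route at 15.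

## Further compounds

F1 | step 9 | (2S,3R)-2-(benzyloxy)-3-[3,5-bis(benzyloxy)phenoxy]-3-[4-(benzyloxy)phenyl]propanal | C(c1ccccc1)Oc1cc(OCc2ccccc2)cc(O[C@H](c2ccc(OCc3ccccc3)cc2)[C@H](OCc2ccccc2)C=O)c1
F2 | step 9 | (2R,3R)-8-bromo-3,5,7-tris(benzyloxy)-2-[4-(benzyloxy)phenyl]chromane | C(c1ccccc1)O[C@@H]1Cc2c(OCc3ccccc3)cc(OCc3ccccc3)c(Br)c2O[C@@H]1c1ccc(OCc2ccccc2)cc1
F3 | step 9 | (2R,3R)-2-(benzyloxy)-3-[3,5-bis(benzyloxy)phenoxy]-3-[4-(benzyloxy)phenyl]-1-[(2R,3R)-3,5,7-tris(benzyloxy)-2-[4-(benzyloxy)phenyl]chroman-8-yl]propan-1-ol (both C1 epimers) | C(c1ccccc1)O[C@@H]1Cc2c(OCc3ccccc3)cc(OCc3ccccc3)c(C(O)[C@@H](OCc3ccccc3)[C@@H](c3ccc(OCc4ccccc4)cc3)Oc3cc(OCc4ccccc4)cc(OCc4ccccc4)c3)c2O[C@@H]1c1ccc(OCc2ccccc2)cc1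
F4 | step 3 | (2R,3R)-2-[4-(benzyloxy)phenyl]-3-(diethoxymethyl)oxirane (cis) | CCOC(OCC)[C@@H]1O[C@@H]1c1ccc(OCc2ccccc2)cc1
F5 | step 3 | (2R,3S)-3-[3,5-bis(benzyloxy)phenoxy]-3-[4-(benzyloxy)phenyl]-1,1-diethoxypropan-2-ol | C(c1ccccc1)Oc1cc(OCc2ccccc2)cc(O[C@@H](c2ccc(OCc3ccccc3)cc2)[C@@H](O)C(OCC)OCC)c1
F6 | step 3 | (2R,3S)-2-(benzyloxy)-3-[3,5-bis(benzyloxy)phenoxy]-3-[4-(benzyloxy)phenyl]propanal diethyl acetal | C(c1ccccc1)Oc1cc(OCc2ccccc2)cc(O[C@@H](c2ccc(OCc3ccccc3)cc2)[C@@H](OCc2ccccc2)C(OCC)OCC)c1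
F7 | step 3 | octa-O-benzyl ent-epiafzelechin-(4α→8)-epiafzelechin (middle unit 2S,3S, 4-aryl trans to O3) | C(c1ccccc1)O[C@@H]1Cc2c(OCc3ccccc3)cc(OCc3ccccc3)c([C@@H]3c4c(OCc5ccccc5)cc(OCc5ccccc5)cc4O[C@@H](c4ccc(OCc5ccccc5)cc4)[C@H]3OCc3ccccc3)c2O[C@@H]1c1ccc(OCc2ccccc2)cc1
F8 | step 10 | 2-[(2R,3R,4β)-8-bromo-3,5,7-tris(benzyloxy)-2-[4-(benzyloxy)phenyl]chroman-4-yl]-3,5-bis(benzyloxy)phenol | Oc1cc(OCc2ccccc2)cc(OCc2ccccc2)c1[C@H]1c2c(OCc3ccccc3)cc(OCc3ccccc3)c(Br)c2O[C@H](c2ccc(OCc3ccccc3)cc2)[C@@H]1OCc1ccccc1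
F9 | step 10 | (2S,3R)-3-[2-(8-bromo-3,5,7,4'-tetra-O-benzyl-epiafzelechin-4β-yl)-3,5-bis(benzyloxy)phenoxy]-3-[4-(benzyloxy)phenyl]-1,1-diethoxypropan-2-ol | CCOC(OCC)[C@@H](O)[C@@H](c1ccc(OCc2ccccc2)cc1)Oc1cc(OCc2ccccc2)cc(OCc2ccccc2)c1[C@H]1c2c(OCc3ccccc3)cc(OCc3ccccc3)c(Br)c2O[C@H](c2ccc(OCc3ccccc3)cc2)[C@@H]1OCc1ccccc1
F10 | step 10 | (2S,3R)-2-(benzyloxy)-3-[2-(8-bromo-3,5,7,4'-tetra-O-benzyl-epiafzelechin-4β-yl)-3,5-bis(benzyloxy)phenoxy]-3-[4-(benzyloxy)phenyl]propanal diethyl acetal | CCOC(OCC)[C@@H](OCc1ccccc1)[C@@H](c1ccc(OCc2ccccc2)cc1)Oc1cc(OCc2ccccc2)cc(OCc2ccccc2)c1[C@H]1c2c(OCc3ccccc3)cc(OCc3ccccc3)c(Br)c2O[C@H](c2ccc(OCc3ccccc3)cc2)[C@@H]1OCc1ccccc1
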